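**Remarks.** TBS = tert-butyldimethylsilyl; TBSO = tert-butyldimethylsilyloxy. Ring compounds keep the locants defined in the first section, also where systematic numbering would run the other way.

## The problem

The target 15 is a cyclohexene with three contiguous substituted carbons. C1 carries an enolised β-diketone chain that ends in a 4-hydroxy-3-methoxystyryl group, C2 a 4-hydroxy-3-methoxyphenyl (guaiacyl) group and C6 a 3,4-dimethoxyphenyl (veratryl) group; C3 is a methylene and C4=C5 the ring alkene. The configuration is 1R,2S,6R: the two aryl groups are cis to each other and the acyl chain is trans to both, so all three substituents can be equatorial. C1 is alpha to a carbonyl group and settles in this arrangement by enolisation. Only C2 and C6 therefore need kinetic control, and as they stand 1,3 to each other, one can direct the other. The alkene must stay at C4=C5, out of conjugation with both aryl groups, although the C6 hydrogen is allylic and benzylic and invites isomerisation or aromatisation. The chain is a vinylogous acid and a Michael acceptor and the phenols are easily oxidised, so strong base, oxidants and hydrogenation are excluded at the end; the two aryl rings, which differ by one O-methyl group, must be told apart from the start. The enabling feature is the 1,5-relationship of C6 and C4 across C1–C2–C3. With C6 as an aryl ketone carbonyl and C4 as a methyl ketone carbonyl, C1–C2 is a Michael bond and C5–C6 an aldol bond, so the ring is the Robinson annulation product of two aryl ketones.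

## Retrosynthesis

**15 ⇒ 14.** Only the two O–Si bonds are cut. Both phenols are carried as TBS ethers because free phenols would not survive the oxidations and the enolate chemistry of the endgame. Silyl ethers are chosen because buffered fluoride leaves the diketone, the alkenes and C6–H alone, whereas benzyl ethers would need hydrogenolysis.

**14 ⇒ 13 ⇒ 11 + 12.** The bond between the central carbon of the diketone and the ring-side carbonyl carbon is cut at the aldol oxidation level. The lithium enolate 12 comes from enone 2, and the acceptor is the ring aldehyde 11.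
- Cutting the same bond at the acyl level would need a hindered carboxylic acid derivative flanked by two aryl-bearing carbons, and freeing that acid from its ester would strip the aryl silyl ether.
- Cutting the styryl C=C by a late condensation would need a methyl diketone and a boron template, which costs more steps.
- The aldol cut reuses 2, so the side chain costs no new building block.
- The forward reaction must add faster than it enolises the α-branched aldehyde, and the oxidation of 13 must stop at the diketone.

**11 ⇒ 10 ⇒ 9.** No skeletal bond is cut; the aldehyde is traced through primary alcohol 10 to methyl ester 9. Two reliable steps are preferred to a partial reduction of a hindered ester.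

**9 ⇒ 8 ⇒ 7 ⇒ 6.** The C6–H bond is cut and oxygen is returned to C4, which leads through allylic carbonate 8 and allylic alcohol 7 to enone 6.
- The neighbouring option is direct conjugate hydride addition to C6 of 6, trapping of the C4 enolate as a triflate and its hydrogenolysis. The step count is the same, but the hydride would have to choose a face at C6 right next to the C1 ester, which sits on the face it must enter. β-Aryl cyclohexenones are also poor substrates for conjugate reduction by bulky borohydrides such as LiBH(s-Bu)3.
- The stereochemical decision is therefore moved to C4, where the C2 aryl group alone should govern a 1,2-reduction. It is then passed to C6 by a stereospecific palladium–formate hydride delivery with allylic transposition.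
- The forward sequence must place the C4 hydroxyl cis to the C2 aryl group and deliver hydride to C6 rather than C4.

**6 ⇒ 2 + 3.** The C1–C2 and C5–C6 bonds are cut. This takes the ring apart into silylated dehydrozingerone 2 and the aroylacetate 3, which together hold all six ring carbons, both ring aryl groups and the C1 carboxyl carbon. No other cut of 6 reaches two such simple ketones. The forward reaction must control the enantioface at C2 and close the ring on the aryl ketone rather than the ester.

**2 ⇒ 1.** The O–Si bond is cut; dehydrozingerone 1 is commercial.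

## Roads not taken

**Alternative 1:** The C1–C6 bond is cut by a lactone-enolate Claisen rearrangement. The silyl ketene acetal of the trans-4-aryl-6-styryl δ-lactone A2 would rearrange through a boat transition state. This forms C1–C6, breaks the allylic C4–O bond, places the alkene at C4=C5 and gives the all-cis acid A1.
- Merits: one pericyclic step sets the ring, the alkene position and the C2/C6 cis relationship by chirality transfer, and it leaves a free carboxyl group. In this respect it is better than the chosen plan, which needs steps 3 to 5 to relay C2 to C6.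
- Weak points: A2 needs two stereocentres set trans in enantiopure form before the key step, which is several steps of its own. Its C4–O bond is a cinnamyl-type bond to an electron-rich styrene and may ionise. C1 comes out cis to both aryl groups and must be inverted later.
- Comparison: the chosen plan sets against this a key step whose two partners are one step from commerce and a catalyst-set absolute configuration, so the whole route is shorter.

**Alternative 2:** The C2–C3 bond is cut. One-electron oxidation of the phenoxide of the all-trans vinylcyclobutane A4 would break the ring bond between C2 and C5, and the allyl radical would reclose on the quinone methide to give ester A3.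
- Merits: A3 arrives with the alkene in place, all three stereocentres in the stable arrangement and the ring phenol free. That is fewer steps after the key step than the chosen plan and one protecting group less.
- Weak points: A4 is an unsymmetrical tetrasubstituted cyclobutane that would have to come from a regio-, diastereo- and enantioselective crossed [2+2] reaction, which is harder than the target itself. The ring expansion has no close precedent, and the phenoxyl radical can also dimerise.
- Comparison: the chosen plan is longer after its key step, but every step is a known reaction type.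

**Alternative 3:** The C1–C2 bond is cut. Fluoride would unmask the phenoxide of A6, acetate would leave to give a para-quinone methide, and the tethered 1,3-dioxane-4,6-dione carbanion would add in a 6-exo closure to the spiro compound A5.
- Merits: the conditions are mild, the aryl groups should come out cis from a chair-like closure, C1 is not stereogenic at that stage and the phenol is freed in the same operation. Setting C2 against C6 directly is more economical than the relay of the chosen plan.
- Weak points: A6 needs a Z-alkene and an enantiopure C6 centre, which takes a long linear sequence. The addition can reverse. A5 must then be degraded by ring opening and decarboxylation before the side chain can be built.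
- Comparison: the chosen plan makes the ring and sets its absolute configuration in one catalytic step from two commercial ketones.

Key step: step 2

Assumption: the (4R)-imidazolidine catalyst from D-phenylalanine is taken to give the 2S series; if the sense of induction is the opposite, its (4S) enantiomer from L-phenylalanine is used and nothing else changes.

## Route

Step 1
Reactants: 1 dehydrozingerone, (E)-4-(4-hydroxy-3-methoxyphenyl)but-3-en-2-one
Product: 2 (E)-4-[4-(TBSO)-3-methoxyphenyl]but-3-en-2-one
Conditions: TBSCl, imidazole, DMF, rt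
Reagents that add atoms: tert-butyldimethylsilyl chloride, CC(C)(C)[Si](C)(C)Cl
Why: Standard silylation of a phenol; the silyl ether keeps the phenol out of the amine catalysis, the oxidations and the enolate step.

Step 2
Reactants: 2 (E)-4-[4-(TBSO)-3-methoxyphenyl]but-3-en-2-one; 3 methyl 3-(3,4-dimethoxyphenyl)-3-oxopropanoate
Product: 6 methyl (1R,2S)-2-[4-(TBSO)-3-methoxyphenyl]-6-(3,4-dimethoxyphenyl)-4-oxocyclohex-5-ene-1-carboxylate, via Michael adduct 4 (not isolated), via aldol adduct 5 (not isolated)
Conditions: (4R)-4-benzyl-1-methylimidazolidine-2-carboxylic acid (10 mol%), EtOH, rt; then p-TsOH·H2O (10 mol%), toluene, 80 °C, under argon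
Reagents that add atoms: none
Why: The secondary amine condenses with the methyl ketone of 2 to an iminium ion, the enol of 3 adds through C1 to the β-carbon C2 on the face left open by the benzyl group of the catalyst, and release of the amine gives 4; this is the known amine-catalysed enantioselective Michael/aldol domino of aroylacetates with benzylideneacetones. The methyl ketone of 4 then attacks the aryl ketone through C5 as its enol or enamine in a 6-(enolendo)-exo-trig aldol closure to 5, in which ester and both aryl groups are expected to be equatorial, and acid removes the tertiary benzylic hydroxyl to give the enone conjugated with the veratryl ring. C2 is under catalyst control; C1 lies between two carbonyl groups in 4 and is vinylogously acidic in 6, so it is under thermodynamic control and should settle trans to the C2 aryl group. The step needs the aldol to choose the aryl ketone over the ester, which the higher electrophilicity of the ketone secures, and the Michael donor to react through its doubly activated C1. The electron-rich aryl group of 2 lowers the electrophilicity of the iminium ion, so long reaction times are expected, and the acid stage also drives any uncyclised 4 through to 6.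

Step 3
Reactants: 6 methyl (1R,2S)-2-[4-(TBSO)-3-methoxyphenyl]-6-(3,4-dimethoxyphenyl)-4-oxocyclohex-5-ene-1-carboxylate
Product: 7 methyl (1R,2S,4R)-2-[4-(TBSO)-3-methoxyphenyl]-6-(3,4-dimethoxyphenyl)-4-hydroxycyclohex-5-ene-1-carboxylate
Conditions: NaBH4, CeCl3·7H2O, MeOH, −20 °C
Reagents that add atoms: none
Why: Luche reduction gives clean 1,2-addition; as with other 5-substituted cyclohexenones the hydride should enter C4 from the face away from the C2 aryl group, which places the hydroxyl cis to that aryl group (4R). The C1 ester is remote from C4 and should not interfere.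

Step 4
Reactants: 7 methyl (1R,2S,4R)-2-[4-(TBSO)-3-methoxyphenyl]-6-(3,4-dimethoxyphenyl)-4-hydroxycyclohex-5-ene-1-carboxylate
Product: 8 methyl (1R,2S,4R)-2-[4-(TBSO)-3-methoxyphenyl]-6-(3,4-dimethoxyphenyl)-4-(methoxycarbonyloxy)cyclohex-5-ene-1-carboxylate
Conditions: ClCO2Me, pyridine, 4-(dimethylamino)pyridine (cat.), CH2Cl2, 0 °C; used without chromatography
Reagents that add atoms: methyl chloroformate, COC(=O)Cl
Why: Acylation of the allylic alcohol with retention at C4; the carbonate ionises under zerovalent palladium at room temperature and leaves only CO2 and methanol.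

Step 5
Reactants: 8 methyl (1R,2S,4R)-2-[4-(TBSO)-3-methoxyphenyl]-6-(3,4-dimethoxyphenyl)-4-(methoxycarbonyloxy)cyclohex-5-ene-1-carboxylate
Product: 9 methyl (1R,2S,6R)-2-[4-(TBSO)-3-methoxyphenyl]-6-(3,4-dimethoxyphenyl)cyclohex-4-ene-1-carboxylate
Conditions: Pd2(dba)3 (2.5 mol%), PBu3 (10 mol%), HCO2H, Et3N, THF, 25–40 °C
Reagents that add atoms: none
Why: Palladium-catalysed formate hydrogenolysis of an allylic carbonate with allylic transposition: zerovalent palladium ionises the carbonate anti to the leaving group, the palladium formate loses CO2 and passes hydride to the more substituted terminus C6 on the palladium face. The C6 hydrogen therefore ends trans to the C2 aryl group and cis to the ester (6R), and the alkene is left at C4=C5; PBu3 is the ligand known to favour the less substituted alkene.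

Step 6
Reactants: 9 methyl (1R,2S,6R)-2-[4-(TBSO)-3-methoxyphenyl]-6-(3,4-dimethoxyphenyl)cyclohex-4-ene-1-carboxylate
Product: 10 [(1R,2S,6R)-2-[4-(TBSO)-3-methoxyphenyl]-6-(3,4-dimethoxyphenyl)cyclohex-4-en-1-yl]methanol
Conditions: i-Bu2AlH, CH2Cl2, −78 to 0 °C
Reagents that add atoms: none
Why: Hydride reduction of the hindered ester to the primary alcohol; aryl silyl ether, alkene and stereocentres are untouched.

Step 7
Reactants: 10 [(1R,2S,6R)-2-[4-(TBSO)-3-methoxyphenyl]-6-(3,4-dimethoxyphenyl)cyclohex-4-en-1-yl]methanol
Product: 11 (1R,2S,6R)-2-[4-(TBSO)-3-methoxyphenyl]-6-(3,4-dimethoxyphenyl)cyclohex-4-ene-1-carbaldehyde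
Conditions: Dess–Martin periodinane, CH2Cl2, rt
Reagents that add atoms: none
Why: Dess–Martin oxidation of a primary alcohol under non-basic conditions; the all-equatorial aldehyde is the thermodynamic C1 epimer, so enolisation cannot erode it.

Step 8
Reactants: 11 (1R,2S,6R)-2-[4-(TBSO)-3-methoxyphenyl]-6-(3,4-dimethoxyphenyl)cyclohex-4-ene-1-carbaldehyde; 2 (E)-4-[4-(TBSO)-3-methoxyphenyl]but-3-en-2-one
Product: 13 (E)-1-[4-(TBSO)-3-methoxyphenyl]-5-hydroxy-5-[(1R,2S,6R)-2-[4-(TBSO)-3-methoxyphenyl]-6-(3,4-dimethoxyphenyl)cyclohex-4-en-1-yl]pent-1-en-3-one (both carbinol epimers), via lithium enolate 12 (not isolated)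
Conditions: 2, LiN(i-Pr)2, THF, −78 °C; then 11, −78 °C; AcOH quench
Reagents that add atoms: none
Why: Kinetic deprotonation of the methyl group of 2 gives the cross-conjugated enolate 12, which adds to the aldehyde in a directed aldol addition. The new carbinol centre is oxidised in the next step, so its configuration does not matter.

Step 9
Reactants: 13 (E)-1-[4-(TBSO)-3-methoxyphenyl]-5-hydroxy-5-[(1R,2S,6R)-2-[4-(TBSO)-3-methoxyphenyl]-6-(3,4-dimethoxyphenyl)cyclohex-4-en-1-yl]pent-1-en-3-one
Product: 14 (2Z,4E)-3-hydroxy-5-[4-(TBSO)-3-methoxyphenyl]-1-[(1R,2S,6R)-2-[4-(TBSO)-3-methoxyphenyl]-6-(3,4-dimethoxyphenyl)cyclohex-4-en-1-yl]penta-2,4-dien-1-one (enol form of the β-diketone)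
Conditions: 2-iodoxybenzoic acid (IBX), EtOAc, 75 °C
Reagents that add atoms: none
Why: IBX oxidation of a β-hydroxy ketone to the β-diketone, a reagent known to stop at the diketone without attacking its central carbon; the protected phenols and the alkenes are not touched, and the product rests as the chelated enol.

Step 10
Reactants: 14 (2Z,4E)-3-hydroxy-5-[4-(TBSO)-3-methoxyphenyl]-1-[(1R,2S,6R)-2-[4-(TBSO)-3-methoxyphenyl]-6-(3,4-dimethoxyphenyl)cyclohex-4-en-1-yl]penta-2,4-dien-1-one
Product: 15 (2Z,4E)-3-hydroxy-5-(4-hydroxy-3-methoxyphenyl)-1-[(1R,2S,6R)-2-(4-hydroxy-3-methoxyphenyl)-6-(3,4-dimethoxyphenyl)cyclohex-4-en-1-yl]penta-2,4-dien-1-one (CNP0290899.1)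
Conditions: Bu4NF, AcOH, THF, 0 °C
Reagents that add atoms: none
Why: Fluoride cleaves both aryl silyl ethers, and acetic acid protonates the phenoxides and the diketone enolate as they form. C1 is alpha to the diketone and stays in its thermodynamic all-equatorial configuration.

## Compound list

1 | dehydrozingerone, (E)-4-(4-hydroxy-3-methoxyphenyl)but-3-en-2-one | CC(=O)/C=C/c1ccc(O)c(OC)c1 | starting material
2 | (E)-4-[4-(TBSO)-3-methoxyphenyl]but-3-en-2-one | CC(=O)/C=C/c1ccc(O[Si](C)(C)C(C)(C)C)c(OC)c1 | intermediate
3 | methyl 3-(3,4-dimethoxyphenyl)-3-oxopropanoate | COC(=O)CC(=O)c1ccc(OC)c(OC)c1 | starting material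
4 | Michael adduct, methyl (3S)-3-[4-(TBSO)-3-methoxyphenyl]-2-(3,4-dimethoxybenzoyl)-5-oxohexanoate, both epimers at the chain C2 | COC(=O)C(C(=O)c1ccc(OC)c(OC)c1)[C@@H](c1ccc(O[Si](C)(C)C(C)(C)C)c(OC)c1)CC(C)=O | intermediate
5 | aldol adduct, methyl (1R,2S,6S)-2-[4-(TBSO)-3-methoxyphenyl]-6-(3,4-dimethoxyphenyl)-6-hydroxy-4-oxocyclohexane-1-carboxylate (expected relative configuration) | COC(=O)[C@@H]1[C@@H](c2ccc(O[Si](C)(C)C(C)(C)C)c(OC)c2)CC(=O)C[C@@]1(O)c1ccc(OC)c(OC)c1 | intermediate
6 | methyl (1R,2S)-2-[4-(TBSO)-3-methoxyphenyl]-6-(3,4-dimethoxyphenyl)-4-oxocyclohex-5-ene-1-carboxylate | COC(=O)[C@@H]1[C@@H](c2ccc(O[Si](C)(C)C(C)(C)C)c(OC)c2)CC(=O)C=C1c1ccc(OC)c(OC)c1 | intermediate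
7 | methyl (1R,2S,4R)-2-[4-(TBSO)-3-methoxyphenyl]-6-(3,4-dimethoxyphenyl)-4-hydroxycyclohex-5-ene-1-carboxylate | COC(=O)[C@@H]1[C@@H](c2ccc(O[Si](C)(C)C(C)(C)C)c(OC)c2)C[C@@H](O)C=C1c1ccc(OC)c(OC)c1 | intermediate
8 | methyl (1R,2S,4R)-2-[4-(TBSO)-3-methoxyphenyl]-6-(3,4-dimethoxyphenyl)-4-(methoxycarbonyloxy)cyclohex-5-ene-1-carboxylate | COC(=O)[C@@H]1[C@@H](c2ccc(O[Si](C)(C)C(C)(C)C)c(OC)c2)C[C@@H](OC(=O)OC)C=C1c1ccc(OC)c(OC)c1 | intermediate
9 | methyl (1R,2S,6R)-2-[4-(TBSO)-3-methoxyphenyl]-6-(3,4-dimethoxyphenyl)cyclohex-4-ene-1-carboxylate | COC(=O)[C@@H]1[C@@H](c2ccc(O[Si](C)(C)C(C)(C)C)c(OC)c2)CC=C[C@H]1c1ccc(OC)c(OC)c1 | intermediate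
10 | [(1R,2S,6R)-2-[4-(TBSO)-3-methoxyphenyl]-6-(3,4-dimethoxyphenyl)cyclohex-4-en-1-yl]methanol | OC[C@@H]1[C@@H](c2ccc(O[Si](C)(C)C(C)(C)C)c(OC)c2)CC=C[C@H]1c1ccc(OC)c(OC)c1 | intermediate
11 | (1R,2S,6R)-2-[4-(TBSO)-3-methoxyphenyl]-6-(3,4-dimethoxyphenyl)cyclohex-4-ene-1-carbaldehyde | O=C[C@@H]1[C@@H](c2ccc(O[Si](C)(C)C(C)(C)C)c(OC)c2)CC=C[C@H]1c1ccc(OC)c(OC)c1 | intermediate
12 | lithium enolate of 2, lithium (E)-4-[4-(TBSO)-3-methoxyphenyl]buta-1,3-dien-2-olate | [Li]OC(=C)/C=C/c1ccc(O[Si](C)(C)C(C)(C)C)c(OC)c1 | intermediate
13 | (E)-1-[4-(TBSO)-3-methoxyphenyl]-5-hydroxy-5-[(1R,2S,6R)-2-[4-(TBSO)-3-methoxyphenyl]-6-(3,4-dimethoxyphenyl)cyclohex-4-en-1-yl]pent-1-en-3-one, both carbinol epimers | COc1cc(/C=C/C(=O)CC(O)[C@@H]2[C@@H](c3ccc(O[Si](C)(C)C(C)(C)C)c(OC)c3)CC=C[C@H]2c2ccc(OC)c(OC)c2)ccc1O[Si](C)(C)C(C)(C)C | intermediate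
14 | (2Z,4E)-3-hydroxy-5-[4-(TBSO)-3-methoxyphenyl]-1-[(1R,2S,6R)-2-[4-(TBSO)-3-methoxyphenyl]-6-(3,4-dimethoxyphenyl)cyclohex-4-en-1-yl]penta-2,4-dien-1-one | COc1cc(/C=C/C(O)=C/C(=O)[C@@H]2[C@@H](c3ccc(O[Si](C)(C)C(C)(C)C)c(OC)c3)CC=C[C@H]2c2ccc(OC)c(OC)c2)ccc1O[Si](C)(C)C(C)(C)C | intermediate
15 | (2Z,4E)-3-hydroxy-5-(4-hydroxy-3-methoxyphenyl)-1-[(1R,2S,6R)-2-(4-hydroxy-3-methoxyphenyl)-6-(3,4-dimethoxyphenyl)cyclohex-4-en-1-yl]penta-2,4-dien-1-one | COc1cc(/C=C/C(O)=C/C(=O)[C@@H]2[C@@H](c3ccc(O)c(OC)c3)CC=C[C@H]2c2ccc(OC)c(OC)c2)ccc1O | target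

## Step count and risk

Total step count: 10. Longest linear sequence: 10 steps (1 to 15); 3 is purchased and 2 is used in steps 2 and 8.

**Step 2 (key step).** The donor aryl group of 2 may make iminium formation and conjugate addition so slow that a non-selective background addition or retro-Michael equilibration erodes the enantiomeric purity. The acid stage may also give some alkene isomer conjugated with the ester. The fallback reverses donor and acceptor for the first bond and sets out from 3. Knoevenagel condensation of 3 with 4-(tert-butyldimethylsilyloxy)-3-methoxybenzaldehyde F1 gives the arylidene ketoester methyl 2-(3,4-dimethoxybenzoyl)-3-[4-(TBSO)-3-methoxyphenyl]prop-2-enoate F2. F2 is a doubly activated acceptor to which acetone adds as its enamine under a chiral primary amine–thiourea catalyst. This forms C2–C3 instead of C1–C2 but gives the same adduct 4, which is closed and dehydrated with p-TsOH·H2O to rejoin the route at 6.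

**Step 5.** Hydride may be delivered to C4 instead of C6, which leaves the alkene in conjugation. The allyl complex may lose stereochemical fidelity by palladium–palladium exchange. Base may remove the acidic C1 hydrogen from the allyl complex and give a cyclohexadiene. The fallback uses a metal-free reductive transposition and sets out from 7. Mitsunobu reaction of 7 with N-isopropylidene-N'-(2-nitrobenzenesulfonyl)hydrazine (PPh3, diethyl azodicarboxylate, THF, 0 °C) gives, with inversion at C4, the sulfonyl hydrazone methyl (1R,2S,4S)-2-[4-(TBSO)-3-methoxyphenyl]-6-(3,4-dimethoxyphenyl)-4-[N-(2-nitrobenzenesulfonyl)-N'-isopropylidenehydrazino]cyclohex-5-ene-1-carboxylate F3. Mild hydrolysis in trifluoroethanol–water releases the allylic diazene methyl (1R,2S,4S)-4-diazenyl-2-[4-(TBSO)-3-methoxyphenyl]-6-(3,4-dimethoxyphenyl)cyclohex-5-ene-1-carboxylate F4. F4 loses nitrogen in a retro-ene shift that places hydrogen on C6 from the nitrogen face and the alkene at C4=C5, and the route is rejoined at 9.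

**Step 3.** Facial selectivity in the 1,2-reduction may be poor or reversed if the conformer with axial C1 and C2 substituents reacts differently from simple 5-substituted cyclohexenones; the C4 epimer would relay the wrong configuration to C6. The fallback is a relay with retention and sets out from 6. Condensation with p-toluenesulfonyl hydrazide gives the tosylhydrazone methyl (1R,2S)-2-[4-(TBSO)-3-methoxyphenyl]-6-(3,4-dimethoxyphenyl)-4-(tosylhydrazono)cyclohex-5-ene-1-carboxylate F5. Reduction with catecholborane and then NaOAc·3H2O gives an allylic diazene that delivers hydrogen to C6 on its own face. If hydride enters C4 syn to the C2 aryl group, this diazene is F4 and the outcome is complementary to the Luche/palladium pair; the route is rejoined at 9.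

**Step 8.** The basic enolate may enolise the hindered α-branched aldehyde, or the aldolate may revert on work-up, so conversion may be low. The fallback is acylation instead of aldol addition and sets out from 11. Pinnick oxidation (NaClO2, NaH2PO4, 2-methyl-2-butene) gives the acid (1R,2S,6R)-2-[4-(TBSO)-3-methoxyphenyl]-6-(3,4-dimethoxyphenyl)cyclohex-4-ene-1-carboxylic acid F6. Carbonyldiimidazole converts it into the acyl imidazole F7, which C-acylates two equivalents of enolate 12 to give 14 directly, without 13 and step 9.

## Further compounds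

F1 | step 2 | 4-(tert-butyldimethylsilyloxy)-3-methoxybenzaldehyde | O=Cc1ccc(O[Si](C)(C)C(C)(C)C)c(OC)c1
F2 | step 2 | methyl 2-(3,4-dimethoxybenzoyl)-3-[4-(TBSO)-3-methoxyphenyl]prop-2-enoate (E/Z mixture) | COC(=O)C(=Cc1ccc(O[Si](C)(C)C(C)(C)C)c(OC)c1)C(=O)c1ccc(OC)c(OC)c1
F3 | step 5 | methyl (1R,2S,4S)-2-[4-(TBSO)-3-methoxyphenyl]-6-(3,4-dimethoxyphenyl)-4-[N-(2-nitrobenzenesulfonyl)-N'-isopropylidenehydrazino]cyclohex-5-ene-1-carboxylate | COC(=O)[C@@H]1[C@@H](c2ccc(O[Si](C)(C)C(C)(C)C)c(OC)c2)C[C@H](N(N=C(C)C)S(=O)(=O)c2ccccc2[N+](=O)[O-])C=C1c1ccc(OC)c(OC)c1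
F4 | step 5 | methyl (1R,2S,4S)-4-diazenyl-2-[4-(TBSO)-3-methoxyphenyl]-6-(3,4-dimethoxyphenyl)cyclohex-5-ene-1-carboxylate | COC(=O)[C@@H]1[C@@H](c2ccc(O[Si](C)(C)C(C)(C)C)c(OC)c2)C[C@H](N=N)C=C1c1ccc(OC)c(OC)c1
F5 | step 3 | methyl (1R,2S)-2-[4-(TBSO)-3-methoxyphenyl]-6-(3,4-dimethoxyphenyl)-4-(tosylhydrazono)cyclohex-5-ene-1-carboxylate | COC(=O)[C@@H]1[C@@H](c2ccc(O[Si](C)(C)C(C)(C)C)c(OC)c2)CC(=NNS(=O)(=O)c2ccc(C)cc2)C=C1c1ccc(OC)c(OC)c1
F6 | step 8 | (1R,2S,6R)-2-[4-(TBSO)-3-methoxyphenyl]-6-(3,4-dimethoxyphenyl)cyclohex-4-ene-1-carboxylic acid | OC(=O)[C@@H]1[C@@H](c2ccc(O[Si](C)(C)C(C)(C)C)c(OC)c2)CC=C[C@H]1c1ccc(OC)c(OC)c1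
F7 | step 8 | 1-[(1R,2S,6R)-2-[4-(TBSO)-3-methoxyphenyl]-6-(3,4-dimethoxyphenyl)cyclohex-4-ene-1-carbonyl]imidazole | O=C(n1ccnc1)[C@@H]1[C@@H](c2ccc(O[Si](C)(C)C(C)(C)C)c(OC)c2)CC=C[C@H]1c1ccc(OC)c(OC)c1
A1 | alternative 1 | all-cis 2-[4-(TBSO)-3-methoxyphenyl]-6-(3,4-dimethoxyphenyl)cyclohex-3-ene-1-carboxylic acid | OC(=O)[C@H]1[C@@H](c2ccc(O[Si](C)(C)C(C)(C)C)c(OC)c2)CC=C[C@H]1c1ccc(OC)c(OC)c1
A2 | alternative 1 | trans-4-[4-(TBSO)-3-methoxyphenyl]-6-[(E)-2-(3,4-dimethoxyphenyl)ethenyl]tetrahydropyran-2-one | O=C1C[C@@H](c2ccc(O[Si](C)(C)C(C)(C)C)c(OC)c2)C[C@H](/C=C/c2ccc(OC)c(OC)c2)O1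
A3 | alternative 2 | methyl trans,trans-2-(4-hydroxy-3-methoxyphenyl)-6-(3,4-dimethoxyphenyl)cyclohex-3-ene-1-carboxylate | COC(=O)[C@@H]1[C@@H](c2ccc(O)c(OC)c2)CC=C[C@H]1c1ccc(OC)c(OC)c1
A4 | alternative 2 | methyl all-trans-2-(4-hydroxy-3-methoxyphenyl)-3-vinyl-4-(3,4-dimethoxyphenyl)cyclobutane-1-carboxylate | COC(=O)[C@@H]1[C@@H](c2ccc(O)c(OC)c2)[C@H](C=C)[C@H]1c1ccc(OC)c(OC)c1
A5 | alternative 3 | spiro 2,2-dimethyl-1,3-dioxane-4,6-dione of cis-2-(4-hydroxy-3-methoxyphenyl)-6-(3,4-dimethoxyphenyl)cyclohex-3-ene | CC1(C)OC(=O)C2(C(=O)O1)[C@@H](c1ccc(O)c(OC)c1)CC=C[C@H]2c1ccc(OC)c(OC)c1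
A6 | alternative 3 | 5-[(Z)-5-acetoxy-1-(3,4-dimethoxyphenyl)-5-[4-(TBSO)-3-methoxyphenyl]pent-2-en-1-yl]-2,2-dimethyl-1,3-dioxane-4,6-dione | CC1(C)OC(=O)C(C(=O)O1)[C@H](c1ccc(OC)c(OC)c1)/C=C\CC(OC(C)=O)c1ccc(O[Si](C)(C)C(C)(C)C)c(OC)c1
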